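**Retrosynthetic overview** (ring atoms: C1 carries the exocyclic CH2, then C2, C3, C4=C5 (C5 carries CO2H), C6, C7 (O-angelate), C8, C9 (CMe2), C10, C11 (OH))
1. Target ⇒ macrocyclic 7-ol 24 by angeloylation at O7 and oxidation of the C5–CH2OH group to CO2H.
2. 24 ⇒ C7–C8: the single eleven-membered ring is formed last, by contraction of a twelve-membered cyclic boronate complex in which C7 is a chiral α-chloroalkyllithium (from an α-chloro sulfoxide) and C8 is the CH2–B(pin) group.
3. Enabling feature: the carbinol carbon C7 stands next to the neopentyl methylene C8 on quaternary C9, so the C7–O bond can come from a C7–B bond and C8, useless as an SN2 or enolate carbon, can migrate from boron to carbon.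
4. Seco chain ⇒ C11–C1 by asymmetric Nozaki–Hiyama–Kishi coupling (sets 11S) of boronate aldehyde 6 (from 3,3-dimethylglutaric anhydride) with vinyl iodide 17; 17 ⇒ C4=C5 by Horner–Wadsworth–Emmons reaction of 4-iodopent-4-enal with a phosphonate made by Michael addition to p-tolyl vinyl sulfoxide.

Key step: step 15

Assumption 1: the NCS/K2CO3 chlorination of the alkyl p-tolyl sulfoxide 19 is taken to give the chloride with inverted sulfur geometry; the sulfinate enantiomer that furnishes 7R is used in step 7.
Assumption 2: the (R)-oxazoline–sulfonamide ligand of step 12 is taken to direct the alkenyl group to the Re face of aldehyde 6; otherwise its enantiomer is used.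

**Step 1**
Reactants: 1 3,3-dimethylglutaric anhydride
Product: 2 5-methoxy-3,3-dimethyl-5-oxopentanoic acid
Conditions: MeOH, reflux
Reagents that add atoms: methanol, CO
Why: Alcoholysis of the symmetric cyclic anhydride (nucleophilic acyl substitution) opens the ring to the half-ester; no stereocentre is formed.

**Step 2**
Reactants: 2 5-methoxy-3,3-dimethyl-5-oxopentanoic acid
Product: 3 1-(1,3-dioxoisoindolin-2-yl) 5-methyl 3,3-dimethylpentanedioate
Conditions: N-hydroxyphthalimide, N,N'-diisopropylcarbodiimide, DMAP (cat.), CH2Cl2, rt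
Reagents that add atoms: N-hydroxyphthalimide, ON1C(=O)c2ccccc2C1=O
Why: Carbodiimide-mediated (Steglich-type) esterification of the free acid gives the redox-active ester; the methyl ester is inert.

**Step 3**
Reactants: 3 1-(1,3-dioxoisoindolin-2-yl) 5-methyl 3,3-dimethylpentanedioate
Product: 5 methyl 3,3-dimethyl-4-(4,4,5,5-tetramethyl-1,3,2-dioxaborolan-2-yl)butanoate, via catechol boronate 4 (not isolated)
Conditions: bis(catecholato)diboron, N,N-dimethylacetamide, blue LEDs, rt; then pinacol, Et3N, rt
Reagents that add atoms: bis(catecholato)diboron, B1(Oc2ccccc2O1)B1Oc2ccccc2O1; pinacol, CC(C)(O)C(C)(C)O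
Why: Photoinduced decarboxylative borylation of the N-acyloxyphthalimide (radical chain, the primary radical is trapped by the diboron–amide adduct) and transesterification with pinacol; the radical is made before any alkene is present, so it cannot cyclise.

**Step 4**
Reactants: 5 methyl 3,3-dimethyl-4-(4,4,5,5-tetramethyl-1,3,2-dioxaborolan-2-yl)butanoate
Product: 6 3,3-dimethyl-4-(4,4,5,5-tetramethyl-1,3,2-dioxaborolan-2-yl)butanal
Conditions: i-Bu2AlH (1.1 equiv), CH2Cl2, −78 °C
Reagents that add atoms: none
Why: Partial ester reduction; the aluminium hemiacetal is stable at −78 °C and gives the aldehyde on work-up, and the alkyl pinacol boronate is untouched.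

**Step 5**
Reactants: 7 pent-4-yn-1-ol
Product: 8 4-iodopent-4-en-1-ol
Conditions: NaI, Me3SiCl, H2O, MeCN, rt
Reagents that add atoms: sodium iodide, [Na+].[I-]
Why: Markovnikov hydroiodination of the terminal alkyne by hydrogen iodide generated in the flask gives the 2-iodo-1-alkene; a transient silyl ether is lost on aqueous work-up.

**Step 6**
Reactants: 8 4-iodopent-4-en-1-ol
Product: 9 4-iodopent-4-enal
Conditions: TEMPO (cat.), PhI(OAc)2, CH2Cl2, rt
Reagents that add atoms: none
Why: Oxoammonium (TEMPO) oxidation stops at the aldehyde and leaves the vinyl iodide alone.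

**Step 7**
Reactants: 10 menthyl 4-methylbenzenesulfinate (whichever enantiomer leads to the 7R chloride); 11 vinylmagnesium bromide
Product: 12 1-(ethenesulfinyl)-4-methylbenzene
Conditions: THF, −78 → −20 °C
Reagents that add atoms: none
Why: Andersen sulfoxide synthesis: the Grignard reagent displaces mentholate at sulfur with inversion, so the sulfinate gives the enantiopure vinyl sulfoxide.

**Step 8**
Reactants: 12 1-(ethenesulfinyl)-4-methylbenzene; 13 triethyl phosphonoacetate
Product: 14 ethyl 2-(diethoxyphosphoryl)-4-[(4-methylphenyl)sulfinyl]butanoate (both epimers at C2)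
Conditions: 13 (2 equiv), NaH (0.2 equiv), THF, rt → 50 °C
Reagents that add atoms: none
Why: Michael addition of the phosphonoacetate carbanion to the vinyl sulfoxide under catalytic base; sulfur configuration is untouched and the new carbon stereocentre is lost in step 9.

**Step 9**
Reactants: 14 ethyl 2-(diethoxyphosphoryl)-4-[(4-methylphenyl)sulfinyl]butanoate; 9 4-iodopent-4-enal
Product: 15 ethyl (2E)-6-iodo-2-{2-[(4-methylphenyl)sulfinyl]ethyl}hepta-2,6-dienoate
Conditions: NaH, THF, 0 °C; then 9, 0 °C → rt
Reagents that add atoms: none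
Why: Horner–Wadsworth–Emmons olefination of the α-branched phosphonoacetate; reversible addition should favour the (E)-enoate with the ester trans to the chain (C3 and C6 cis), the minor isomer being removed by chromatography.

**Step 10**
Reactants: 15 ethyl (2E)-6-iodo-2-{2-[(4-methylphenyl)sulfinyl]ethyl}hepta-2,6-dienoate
Product: 16 (2E)-6-iodo-2-{2-[(4-methylphenyl)sulfinyl]ethyl}hepta-2,6-dien-1-ol
Conditions: i-Bu2AlH (2.5 equiv), CH2Cl2, −78 °C
Reagents that add atoms: none
Why: 1,2-Reduction of the enoate to the allylic alcohol; at −78 °C the sulfoxide and the vinyl iodide should survive and the alkene geometry is kept.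

**Step 11**
Reactants: 16 (2E)-6-iodo-2-{2-[(4-methylphenyl)sulfinyl]ethyl}hepta-2,6-dien-1-ol
Product: 17 tert-butyl{[(2E)-6-iodo-2-{2-[(4-methylphenyl)sulfinyl]ethyl}hepta-2,6-dien-1-yl]oxy}dimethylsilane
Conditions: TBSCl, imidazole, DMF, rt
Reagents that add atoms: tert-butyldimethylsilyl chloride, CC(C)(C)[Si](C)(C)Cl
Why: Standard silylation of the primary allylic alcohol; the silyl chloride is used because a silyl triflate would activate the sulfoxide.

**Step 12**
Reactants: 17 tert-butyl{[(2E)-6-iodo-2-{2-[(4-methylphenyl)sulfinyl]ethyl}hepta-2,6-dien-1-yl]oxy}dimethylsilane; 6 3,3-dimethyl-4-(4,4,5,5-tetramethyl-1,3,2-dioxaborolan-2-yl)butanal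
Product: 18 (4S,8E)-9-{[tert-butyl(dimethyl)silyl]oxymethyl}-2,2-dimethyl-5-methylidene-11-[(4-methylphenyl)sulfinyl]-1-(4,4,5,5-tetramethyl-1,3,2-dioxaborolan-2-yl)undec-8-en-4-ol
Conditions: CrCl2 (3 equiv), (R)-N-[2-(4-isopropyl-4,5-dihydro-1,3-oxazol-2-yl)-6-methylphenyl]methanesulfonamide, Et3N, NiCl2(2,9-dimethyl-1,10-phenanthroline) (cat.), THF, rt
Reagents that add atoms: none
Why: Nozaki–Hiyama–Kishi coupling (oxidative addition of the C–I bond to zerovalent nickel, transmetalation to trivalent chromium, carbonyl addition); the chiral sulfonamide ligand on chromium directs addition to the Re face of the aldehyde and so sets 11S (C4 of this chain), while boronate, sulfoxide and silyl ether are tolerated.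

**Step 13**
Reactants: 18 (the 4S alcohol of step 12)
Product: 19 the 4-O-tert-butyldimethylsilyl ether of 18
Conditions: TBSCl, imidazole, DMAP (cat.), DMF, 40 °C
Reagents that add atoms: tert-butyldimethylsilyl chloride, CC(C)(C)[Si](C)(C)Cl
Why: Silylation of the secondary allylic alcohol protects C11–OH from the chlorosulfonium species of step 14 and the organolithium of step 15.

**Step 14**
Reactants: 19 the 4-O-tert-butyldimethylsilyl ether of 18
Product: 20 the (11R)-11-chloro derivative of 19 [(7R) in ring numbering]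
Conditions: N-chlorosuccinimide (1.1 equiv), K2CO3, CH2Cl2, 0 °C → rt
Reagents that add atoms: N-chlorosuccinimide, ClN1C(=O)CCC1=O
Why: α-Chlorination of an alkyl aryl sulfoxide (S-chlorination, loss of the α-proton, chloride return to carbon); the chosen sulfur configuration directs chlorine to give the (7R)-chloride, the minor C7 epimer being removed by chromatography.

**Step 15**
Reactants: 20 the (11R)-11-chloro derivative of 19
Product: 24 (4E,7S,11S)-11-[tert-butyl(dimethyl)silyl]oxy-5-{[tert-butyl(dimethyl)silyl]oxymethyl}-9,9-dimethyl-1-methylidenecycloundec-4-en-7-ol, via α-chloroalkyllithium 21 (not isolated), via cyclic lithium boronate complex 22 (not isolated), via macrocyclic pinacol boronate 23 (not isolated)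
Conditions: 20 and t-BuLi (1.1 equiv) added simultaneously by syringe pump to THF (final 0.002 M), −78 °C; warm to rt; then aq. NaOH, H2O2, 0 °C
Reagents that add atoms: tert-butyllithium, [Li]C(C)(C)C (lithium stays in intermediates 21 and 22 only); hydrogen peroxide, OO
Why: Proposed new method: sulfoxide–lithium exchange (t-BuLi attacks sulfur, C7 leaves with retention) gives the configurationally defined α-chloroalkyllithium 21, whose carbanion adds to the remote pinacol boronate to give the cyclic complex 22; on warming C8 shifts from boron to C7 anti to the C–Cl bond (1,2-metallate rearrangement, inversion at C7) to give 23, and oxidation replaces boron by oxygen with retention. The closest known reaction is the intermolecular stereospecific reagent-controlled homologation of pinacol boronates by α-chloroalkyllithiums generated in situ by sulfoxide–lithium exchange; the intramolecular, ring-forming version is new. Ring closure: a twelve-membered ring containing boron is closed first by attack of C7 on trigonal boron (exo mode at boron), and the eleven-membered carbocycle then forms by ring contraction, C8 displacing chloride at C7 within the B–C7 unit (three-centre exo-tet shift), so no end-to-end C–C macrocyclisation is needed. C7 is the only new stereocentre and is controlled by the (7R) configuration of 20: retention in exchange and borylation, inversion in the shift and retention in the oxidation give 7S, and C11 is untouched. The step needs exchange at sulfur to outrun addition of t-BuLi to boron (the hindered base and the neopentyl boronate favour this), capture of the short-lived carbenoid by its own boronate before it decomposes (pseudo-high dilution against oligomers; the C9 gem-dimethyl group, the C1 methylene and the cis-related C3 and C6 on the C4=C5 bond fold the chain), and migration of carbon rather than oxygen (C8 is the only carbon ligand on boron besides C7).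

**Step 16**
Reactants: 24 the macrocyclic 7-ol of step 15; 25 angelic acid [(2Z)-2-methylbut-2-enoic acid]
Product: 27 (4E,7S,11S)-11-[tert-butyl(dimethyl)silyl]oxy-5-{[tert-butyl(dimethyl)silyl]oxymethyl}-9,9-dimethyl-1-methylidenecycloundec-4-en-7-yl (2Z)-2-methylbut-2-enoate, via mixed anhydride 26 (not isolated)
Conditions: 25, 2,4,6-trichlorobenzoyl chloride, Et3N, toluene, rt; then 24, 80 °C
Reagents that add atoms: 2,4,6-trichlorobenzoyl chloride, O=C(Cl)c1c(Cl)cc(Cl)cc1Cl (its atoms stay in intermediate 26 only)
Why: Yamaguchi-type esterification through the mixed anhydride, run without nucleophilic catalyst so that the (Z)-angelate is not isomerised to the tiglate; the alcohol attacks the less hindered angeloyl carbonyl and C7 keeps its configuration.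

**Step 17**
Reactants: 27 the bis-silylated angelate of step 16
Product: 28 (4E,7S,11S)-11-hydroxy-5-(hydroxymethyl)-9,9-dimethyl-1-methylidenecycloundec-4-en-7-yl (2Z)-2-methylbut-2-enoate
Conditions: HF·pyridine, pyridine, THF, 0 °C → rt
Reagents that add atoms: none
Why: Fluoride cleavage of both silyl ethers under buffered conditions leaves the angelate ester and the allylic alcohols intact.

**Step 18**
Reactants: 28 the diol of step 17
Product: 29 (4E,7S,11S)-5-formyl-11-hydroxy-9,9-dimethyl-1-methylidenecycloundec-4-en-7-yl (2Z)-2-methylbut-2-enoate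
Conditions: TEMPO (cat.), PhI(OAc)2, CH2Cl2, rt
Reagents that add atoms: none
Why: TEMPO/PhI(OAc)2 oxidises the primary allylic alcohol much faster than the secondary one at C11, giving the enal without touching C11–OH.

**Step 19**
Reactants: 29 the enal of step 18
Product: 30 (4E,7S,11S)-11-hydroxy-9,9-dimethyl-7-{[(2Z)-2-methylbut-2-enoyl]oxy}-1-methylidenecycloundec-4-ene-5-carboxylic acid (target)
Conditions: NaClO2, NaH2PO4, 2-methylbut-2-ene, t-BuOH/H2O, rt
Reagents that add atoms: sodium chlorite, [Na+].[O-]Cl=O
Why: Pinnick oxidation converts the enal to the acid; 2-methylbut-2-ene scavenges hypochlorous acid and so protects the alkenes.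

**Compound list**
1 | 3,3-dimethylglutaric anhydride | CC1(C)CC(=O)OC(=O)C1 | starting material
2 | 5-methoxy-3,3-dimethyl-5-oxopentanoic acid | COC(=O)CC(C)(C)CC(=O)O | intermediate
3 | 1-(1,3-dioxoisoindolin-2-yl) 5-methyl 3,3-dimethylpentanedioate | COC(=O)CC(C)(C)CC(=O)ON1C(=O)c2ccccc2C1=O | intermediate
4 | methyl 4-(1,3,2-benzodioxaborol-2-yl)-3,3-dimethylbutanoate (not isolated) | COC(=O)CC(C)(C)CB1Oc2ccccc2O1 | intermediate
5 | methyl 3,3-dimethyl-4-(4,4,5,5-tetramethyl-1,3,2-dioxaborolan-2-yl)butanoate | COC(=O)CC(C)(C)CB1OC(C)(C)C(C)(C)O1 | intermediate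
6 | 3,3-dimethyl-4-(4,4,5,5-tetramethyl-1,3,2-dioxaborolan-2-yl)butanal | O=CCC(C)(C)CB1OC(C)(C)C(C)(C)O1 | intermediate
7 | pent-4-yn-1-ol | C#CCCCO | starting material
8 | 4-iodopent-4-en-1-ol | C=C(I)CCCO | intermediate
9 | 4-iodopent-4-enal | C=C(I)CCC=O | intermediate
10 | menthyl 4-methylbenzenesulfinate (crystalline diastereomer; the structures do not show the hand of the menthyl or sulfinyl groups) | CC(C)C1CCC(C)CC1OS(=O)c1ccc(C)cc1 | starting material
11 | vinylmagnesium bromide | C=C[Mg]Br | starting material
12 | 1-(ethenesulfinyl)-4-methylbenzene | C=CS(=O)c1ccc(C)cc1 | intermediate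
13 | triethyl phosphonoacetate | CCOC(=O)CP(=O)(OCC)OCC | starting material
14 | ethyl 2-(diethoxyphosphoryl)-4-[(4-methylphenyl)sulfinyl]butanoate (both C2 epimers) | CCOC(=O)C(CCS(=O)c1ccc(C)cc1)P(=O)(OCC)OCC | intermediate
15 | ethyl (2E)-6-iodo-2-{2-[(4-methylphenyl)sulfinyl]ethyl}hepta-2,6-dienoate | C=C(I)CC/C=C(/C(=O)OCC)CCS(=O)c1ccc(C)cc1 | intermediate
16 | (2E)-6-iodo-2-{2-[(4-methylphenyl)sulfinyl]ethyl}hepta-2,6-dien-1-ol | C=C(I)CC/C=C(/CO)CCS(=O)c1ccc(C)cc1 | intermediate
17 | tert-butyldimethylsilyl ether of 16 | C=C(I)CC/C=C(/CO[Si](C)(C)C(C)(C)C)CCS(=O)c1ccc(C)cc1 | intermediate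
18 | (4S,8E)-seco alcohol (boronate at C1 of the chain, sulfoxide at C11) | CC1(C)OB(CC(C)(C)C[C@H](O)C(=C)CC/C=C(/CO[Si](C)(C)C(C)(C)C)CCS(=O)c2ccc(C)cc2)OC1(C)C | intermediate
19 | 4-O-tert-butyldimethylsilyl ether of 18 | CC1(C)OB(CC(C)(C)C[C@H](O[Si](C)(C)C(C)(C)C)C(=C)CC/C=C(/CO[Si](C)(C)C(C)(C)C)CCS(=O)c2ccc(C)cc2)OC1(C)C | intermediate
20 | (11R)-11-chloro derivative of 19 | CC1(C)OB(CC(C)(C)C[C@H](O[Si](C)(C)C(C)(C)C)C(=C)CC/C=C(/CO[Si](C)(C)C(C)(C)C)C[C@@H](Cl)S(=O)c2ccc(C)cc2)OC1(C)C | intermediate
21 | α-chloroalkyllithium from 20 (not isolated) | CC1(C)OB(CC(C)(C)C[C@H](O[Si](C)(C)C(C)(C)C)C(=C)CC/C=C(/CO[Si](C)(C)C(C)(C)C)C[C@@H](Cl)[Li])OC1(C)C | intermediate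
22 | cyclic lithium boronate complex, twelve-membered ring through boron (not isolated) | [Li+].CC1(C)O[B-]2(OC1(C)C)CC(C)(C)C[C@H](O[Si](C)(C)C(C)(C)C)C(=C)CC/C=C(/CO[Si](C)(C)C(C)(C)C)C[C@H]2Cl | intermediate
23 | macrocyclic pinacol boronate, boron on C7 (not isolated) | C=C1CC/C=C(/CO[Si](C)(C)C(C)(C)C)C[C@@H](B2OC(C)(C)C(C)(C)O2)CC(C)(C)C[C@@H]1O[Si](C)(C)C(C)(C)C | intermediate
24 | (4E,7S,11S)-macrocyclic 7-ol, silyl ethers at O11 and on the C5–CH2O group | C=C1CC/C=C(/CO[Si](C)(C)C(C)(C)C)C[C@@H](O)CC(C)(C)C[C@@H]1O[Si](C)(C)C(C)(C)C | intermediate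
25 | angelic acid, (2Z)-2-methylbut-2-enoic acid | C/C=C(/C)C(=O)O | starting material
26 | (2Z)-2-methylbut-2-enoic 2,4,6-trichlorobenzoic anhydride (not isolated) | C/C=C(/C)C(=O)OC(=O)c1c(Cl)cc(Cl)cc1Cl | intermediate
27 | 7-O-angelate of 24 | C=C1CC/C=C(/CO[Si](C)(C)C(C)(C)C)C[C@@H](OC(=O)/C(C)=C\C)CC(C)(C)C[C@@H]1O[Si](C)(C)C(C)(C)C | intermediate
28 | desilylated diol angelate | C=C1CC/C=C(/CO)C[C@@H](OC(=O)/C(C)=C\C)CC(C)(C)C[C@@H]1O | intermediate
29 | enal angelate | C=C1CC/C=C(/C=O)C[C@@H](OC(=O)/C(C)=C\C)CC(C)(C)C[C@@H]1O | intermediate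
30 | (4E,7S,11S)-11-hydroxy-9,9-dimethyl-7-{[(2Z)-2-methylbut-2-enoyl]oxy}-1-methylidenecycloundec-4-ene-5-carboxylic acid | C=C1CC/C=C(/C(=O)O)C[C@@H](OC(=O)/C(C)=C\C)CC(C)(C)C[C@@H]1O | target

**Total step count:** 19 steps. **Longest linear sequence:** 13 steps (steps 5, 6 and 9–19 from pent-4-yn-1-ol; equally steps 7–19 from the menthyl sulfinate).

**Steps most likely to fail**

1. Step 15 (proposed new method). What may go wrong: the lithium carbenoid may be captured by the boronate of a second molecule (oligomerisation), may decompose by α-elimination or be protonated before the twelve-membered boronate ring closes, or t-BuLi may add to boron in competition with the exchange at sulfur. Fallback with known chemistry, setting out from aldehyde 6 and returning at alcohol 24: the C7–C8 bond is made intermolecularly and the ring is closed at C11–C1 by an intramolecular Nozaki–Hiyama–Kishi reaction. Aldehyde 6 is protected (HC(OMe)3, MeOH, TsOH cat.) as 2-(4,4-dimethoxy-2,2-dimethylbutyl)-4,4,5,5-tetramethyl-1,3,2-dioxaborolane F1. Zweifel olefination (vinyllithium, then I2, then NaOMe) joins C7 to C8 and should give 6,6-dimethoxy-4,4-dimethylhex-1-ene F2. Epoxidation (mCPBA, NaHCO3) gives racemic 2-(4,4-dimethoxy-2,2-dimethylbutyl)oxirane F3, and hydrolytic kinetic resolution with (S,S)-(salen)Co(OAc) (trivalent cobalt, 0.55 equiv H2O) should leave (2S)-2-(4,4-dimethoxy-2,2-dimethylbutyl)oxirane F4, which fixes C7. Opening of F4 at its terminal carbon by the sodium salt of 13, with lactonisation, gives diethyl [(5S)-5-(4,4-dimethoxy-2,2-dimethylbutyl)-2-oxooxolan-3-yl]phosphonate F5. Its Horner–Wadsworth–Emmons reaction with aldehyde 9 gives the (E)-alkylidene lactone F6, and acetal hydrolysis (aqueous AcOH) gives the lactone aldehyde F7. CrCl2 with NiCl2 (cat.) in DMSO at high dilution closes the eleven-membered ring to the macrocyclic hydroxy lactone F8 (the ligand of step 12 can be added to favour 11S). Silylation (TBSCl, imidazole) gives the silyl ether F9, i-Bu2AlH opens the lactone to the macrocyclic diol F10, and selective silylation of its primary allylic hydroxyl gives 24.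

2. Step 14. What may go wrong: the sulfur-to-carbon induction in the chlorination may be low, and chlorine may be transferred to an alkene. Fallback, setting out from 19 and returning at 27: the C7 configuration is corrected at the esterification stage instead of at the chlorination. The (7S)-chloride, the C7 epimer of 20 F11, is separated and put through the ring contraction of step 15, which should give the (7R)-alcohol, the C7 epimer of 24 F12. Mitsunobu esterification of F12 with angelic acid 25 (PPh3, diisopropyl azodicarboxylate, toluene, 0 °C) inverts C7 while installing the angelate and gives 27. Both chloride epimers are thus usable.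

3. Step 12. What may go wrong: poor facial selectivity in the ligand-controlled addition to the unbranched aldehyde. Fallback, setting out from 17 and 6 and returning at 18: the coupling is run without chiral ligand (CrCl2, NiCl2 cat., DMF) to give the C11-epimeric alcohols, the epimer mixture of 18 F13. Dess–Martin oxidation gives the α-methylene ketone F14, and Corey–Bakshi–Shibata reduction with the (R)-oxazaborolidine and catecholborane at −78 °C, the alkenyl group acting as the larger substituent, should give 18 with 11S set by the reagent.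

**Further compounds**
F1 | step 15 | 2-(4,4-dimethoxy-2,2-dimethylbutyl)-4,4,5,5-tetramethyl-1,3,2-dioxaborolane | COC(OC)CC(C)(C)CB1OC(C)(C)C(C)(C)O1
F2 | step 15 | 6,6-dimethoxy-4,4-dimethylhex-1-ene | C=CCC(C)(C)CC(OC)OC
F3 | step 15 | racemic 2-(4,4-dimethoxy-2,2-dimethylbutyl)oxirane | COC(OC)CC(C)(C)CC1CO1
F4 | step 15 | (2S)-2-(4,4-dimethoxy-2,2-dimethylbutyl)oxirane | COC(OC)CC(C)(C)C[C@H]1CO1
F5 | step 15 | diethyl [(5S)-5-(4,4-dimethoxy-2,2-dimethylbutyl)-2-oxooxolan-3-yl]phosphonate (both C3 epimers) | CCOP(=O)(OCC)C1C[C@H](CC(C)(C)CC(OC)OC)OC1=O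
F6 | step 15 | (3E,5S)-5-(4,4-dimethoxy-2,2-dimethylbutyl)-3-(4-iodopent-4-en-1-ylidene)oxolan-2-one | C=C(I)CC/C=C1\C[C@H](CC(C)(C)CC(OC)OC)OC1=O
F7 | step 15 | 4-[(2S,4E)-4-(4-iodopent-4-en-1-ylidene)-5-oxooxolan-2-yl]-3,3-dimethylbutanal | C=C(I)CC/C=C1\C[C@H](CC(C)(C)CC=O)OC1=O
F8 | step 15 | macrocyclic hydroxy lactone (7S,11S; C5 carboxyl lactonised onto O7) | C=C1CC/C=C2\C[C@H](CC(C)(C)C[C@@H]1O)OC2=O
F9 | step 15 | 11-O-tert-butyldimethylsilyl ether of F8 | C=C1CC/C=C2\C[C@H](CC(C)(C)C[C@@H]1O[Si](C)(C)C(C)(C)C)OC2=O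
F10 | step 15 | macrocyclic diol (7-OH and C5–CH2OH free, O11 silylated) | C=C1CC/C=C(/CO)C[C@@H](O)CC(C)(C)C[C@@H]1O[Si](C)(C)C(C)(C)C
F11 | step 14 | (11S)-11-chloro epimer of 20 [(7S) in ring numbering] | CC1(C)OB(CC(C)(C)C[C@H](O[Si](C)(C)C(C)(C)C)C(=C)CC/C=C(/CO[Si](C)(C)C(C)(C)C)C[C@H](Cl)S(=O)c2ccc(C)cc2)OC1(C)C
F12 | step 14 | (7R)-epimer of 24 | C=C1CC/C=C(/CO[Si](C)(C)C(C)(C)C)C[C@H](O)CC(C)(C)C[C@@H]1O[Si](C)(C)C(C)(C)C
F13 | step 12 | mixture of both C4 epimers of 18 (C11 in ring numbering) | CC1(C)OB(CC(C)(C)CC(O)C(=C)CC/C=C(/CO[Si](C)(C)C(C)(C)C)CCS(=O)c2ccc(C)cc2)OC1(C)C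
F14 | step 12 | 4-oxo analogue of 18 (α-methylene ketone) | CC1(C)OB(CC(C)(C)CC(=O)C(=C)CC/C=C(/CO[Si](C)(C)C(C)(C)C)CCS(=O)c2ccc(C)cc2)OC1(C)C
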